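## Retrosynthetic overview

1. The target is the silyl-deprotected form of a (2S)-3'-O-TBS flavanone. Rings C and A of that flavanone are both made in one pot from a linear (9S)-9-aryl-9-hydroxy-2-geranyl-3,5,7-trioxononanoate tert-butyl ester.
2. Ring C closes first (9-OH onto the C5 ketone, then dehydration to a 2,3-dihydro-4-pyranone). Ring A closes second (C1 acylketene onto pyranone C5, then aromatisation). O1 is committed before the arene exists, which fixes 6-geranyl over 8-geranyl.
3. The flavanone C2 stereocentre is the C9 carbinol of the chain; its C–O bond is never broken.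
4. The chain comes from a Claisen coupling of the trianion of tert-butyl 2-geranyl-3,5-dioxohexanoate (C1–C6) with an (S)-3-aryl-3-hydroxy thioester (C7–C9).
5. The thioester comes from TBS-isovanillin by a catalytic asymmetric acetate Mukaiyama aldol; the dioxohexanoate comes from tert-butyl acetoacetate by C2-geranylation and γ-acetylation. Ring B is bought.

Assumption: the (S)-BINOL/Ti(OiPr)4 catalyst attacks the Si face of the aryl aldehyde (as in its allylations), giving the (S)-carbinol; the sense is checked on compound 5 (Mosher ester) and the (R)-ligand is used if it proves opposite.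
Assumption: ketene thioacetal 3 is purchased (otherwise one step from S-tert-butyl thioacetate with LDA/TMSCl).

Geranyl = (2E)-3,7-dimethylocta-2,6-dien-1-yl. Polyketo compounds are drawn as keto tautomers.

## Route

Step 1
Reactants: 1 isovanillin (3-hydroxy-4-methoxybenzaldehyde)
Product: 2 3-(tert-butyldimethylsilyloxy)-4-methoxybenzaldehyde
Conditions: TBSCl (1.1 equiv), imidazole (2 equiv), DMF, rt
Reagents that add atoms: tert-butyldimethylsilyl chloride, CC(C)(C)[Si](C)(C)Cl
Why: Imidazole-promoted silyl ether formation masks the only acidic OH of ring B so that the Lewis-acid aldol and the polyanion step are not disturbed.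

Step 2
Reactants: 2 3-(tert-butyldimethylsilyloxy)-4-methoxybenzaldehyde; 3 1-(tert-butylsulfanyl)-1-(trimethylsilyloxy)ethene
Product: 5 S-tert-butyl (3S)-3-[3-(tert-butyldimethylsilyloxy)-4-methoxyphenyl]-3-hydroxypropanethioate, via O-TMS aldol adduct 4 (not isolated)
Conditions: (S)-BINOL (20 mol %), Ti(OiPr)4 (20 mol %), 4 Å MS, Et2O, −20 °C; then 1 M HCl, THF, 0 °C
Reagents that add atoms: none
Why: BINOL–Ti(IV)-catalysed asymmetric Mukaiyama acetate aldol in which the (S)-ligand directs the ketene thioacetal to the Si face of the aldehyde, setting C3 as (S) (the future flavanone C2), while brief dilute acid cleaves only the O-TMS group and leaves the aryl TBS ether.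

Step 3
Reactants: 6 tert-butyl acetoacetate; 7 geranyl bromide
Product: 8 tert-butyl 2-geranyl-3-oxobutanoate (racemic at C2)
Conditions: 6 (1.5 equiv), NaH (1.1 equiv), THF, 0 °C; then 7, rt
Reagents that add atoms: none
Why: Acetoacetic ester C-alkylation by SN2 at the primary allylic bromide (E-olefin retained, excess 6 suppresses dialkylation); the racemic C2 centre later becomes aromatic C6.

Step 4
Reactants: 8 tert-butyl 2-geranyl-3-oxobutanoate; 9 N-methoxy-N-methylacetamide
Product: 10 tert-butyl 2-geranyl-3,5-dioxohexanoate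
Conditions: LDA (2.2 equiv), THF, −78 → 0 °C; then 9, −78 → −20 °C; 1 M HCl quench
Reagents that add atoms: none
Why: Weiler-type acetoacetate dianion reacts at its γ-carbon with the Weinreb amide (Claisen-type γ-acylation), the chelated tetrahedral intermediate preventing over-addition.

Step 5
Reactants: 10 tert-butyl 2-geranyl-3,5-dioxohexanoate; 5 S-tert-butyl (3S)-3-[3-(tert-butyldimethylsilyloxy)-4-methoxyphenyl]-3-hydroxypropanethioate
Product: 11 tert-butyl (9S)-9-[3-(tert-butyldimethylsilyloxy)-4-methoxyphenyl]-2-geranyl-9-hydroxy-3,5,7-trioxononanoate (mixture at C2)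
Conditions: 10 (2.5 equiv), LDA (7.5 equiv), THF, −78 → 0 °C; then 5, −78 → −40 °C; AcOH quench at −78 °C; rapid chromatography on deactivated silica
Reagents that add atoms: none
Why: Harris-type polyanion Claisen condensation in which the 2,4,6-trianion reacts only at its last-formed terminal carbanion (C6) with the thioester, the excess trianion serving as base for the carbinol and the product, so C9 is untouched and stays (S).

Step 6
Reactants: 11 tert-butyl (9S)-9-[3-(tert-butyldimethylsilyloxy)-4-methoxyphenyl]-2-geranyl-9-hydroxy-3,5,7-trioxononanoate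
Product: 15 (2S)-5,7-dihydroxy-6-geranyl-2-(3-hydroxy-4-methoxyphenyl)-2,3-dihydro-4H-chromen-4-one, via dihydropyranone ester 12 (not isolated), via acylketene 13 (not isolated), via silyl-protected flavanone 14 (not isolated)
Conditions: PPTS (10 mol %), 4 Å MS, PhCl (0.005 M), 45 °C, 2 h; then 130 °C, 2 h; cool to 0 °C, TBAF/AcOH (1:1, 2 equiv), THF, 1 h
Reagents that add atoms: none
Why: Proposed new method: at 45 °C the C9 hydroxyl adds to the C5 ketone and the hemiketal dehydrates (known mild-acid cyclodehydration of δ-hydroxy-β-diketones to 2,3-dihydro-4H-pyran-4-ones; the C9–O bond is never broken, so (S) is retained), then at 130 °C the tert-butyl β-keto ester loses tert-butanol to give acylketene 13 (known thermal acylketene generation from tert-butyl acetoacetates), whose C3-enol is a dienylketene that closes by 6π-electrocyclisation onto the pyranone C5 and tautomerises to the phloroglucinol ring (closest known types: the final dienylketene electrocyclisation of the Danheiser benzannulation and the Claisen-mode cyclisation of 3,5,7-triketo esters to acylphloroglucinols); sieves remove the water that would quench the ketene, high dilution suppresses ketene dimerisation, and buffered fluoride cleaves only the aryl silyl ether without epimerising C2.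

## Compound list

1 | isovanillin | COc1ccc(C=O)cc1O | starting material
2 | 3-(tert-butyldimethylsilyloxy)-4-methoxybenzaldehyde | COc1ccc(C=O)cc1O[Si](C)(C)C(C)(C)C | intermediate
3 | 1-(tert-butylsulfanyl)-1-(trimethylsilyloxy)ethene | C=C(O[Si](C)(C)C)SC(C)(C)C | starting material
4 | S-tert-butyl (3S)-3-[3-(tert-butyldimethylsilyloxy)-4-methoxyphenyl]-3-(trimethylsilyloxy)propanethioate | CC(C)(C)SC(=O)C[C@H](O[Si](C)(C)C)c1ccc(OC)c(O[Si](C)(C)C(C)(C)C)c1 | intermediate (not isolated)
5 | S-tert-butyl (3S)-3-[3-(tert-butyldimethylsilyloxy)-4-methoxyphenyl]-3-hydroxypropanethioate | CC(C)(C)SC(=O)C[C@H](O)c1ccc(OC)c(O[Si](C)(C)C(C)(C)C)c1 | intermediate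
6 | tert-butyl acetoacetate | CC(=O)CC(=O)OC(C)(C)C | starting material
7 | geranyl bromide | BrC/C=C(\C)CCC=C(C)C | starting material
8 | tert-butyl 2-geranyl-3-oxobutanoate | CC(=O)C(C/C=C(\C)CCC=C(C)C)C(=O)OC(C)(C)C | intermediate
9 | N-methoxy-N-methylacetamide | CC(=O)N(C)OC | starting material
10 | tert-butyl 2-geranyl-3,5-dioxohexanoate | CC(=O)CC(=O)C(C/C=C(\C)CCC=C(C)C)C(=O)OC(C)(C)C | intermediate
11 | tert-butyl (9S)-9-[3-(tert-butyldimethylsilyloxy)-4-methoxyphenyl]-2-geranyl-9-hydroxy-3,5,7-trioxononanoate | CC(C)(C)OC(=O)C(C/C=C(\C)CCC=C(C)C)C(=O)CC(=O)CC(=O)C[C@H](O)c1ccc(OC)c(O[Si](C)(C)C(C)(C)C)c1 | intermediate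
12 | tert-butyl 4-{(2S)-2-[3-(tert-butyldimethylsilyloxy)-4-methoxyphenyl]-4-oxo-3,4-dihydro-2H-pyran-6-yl}-2-geranyl-3-oxobutanoate | CC(C)(C)OC(=O)C(C/C=C(\C)CCC=C(C)C)C(=O)CC1=CC(=O)C[C@@H](c2ccc(OC)c(O[Si](C)(C)C(C)(C)C)c2)O1 | intermediate (not isolated)
13 | 4-{(2S)-2-[3-(tert-butyldimethylsilyloxy)-4-methoxyphenyl]-4-oxo-3,4-dihydro-2H-pyran-6-yl}-2-geranyl-but-1-ene-1,3-dione (acylketene) | O=C=C(C/C=C(\C)CCC=C(C)C)C(=O)CC1=CC(=O)C[C@@H](c2ccc(OC)c(O[Si](C)(C)C(C)(C)C)c2)O1 | intermediate (not isolated)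
14 | (2S)-2-[3-(tert-butyldimethylsilyloxy)-4-methoxyphenyl]-6-geranyl-5,7-dihydroxy-2,3-dihydro-4H-chromen-4-one | COc1ccc([C@@H]2CC(=O)c3c(cc(O)c(C/C=C(\C)CCC=C(C)C)c3O)O2)cc1O[Si](C)(C)C(C)(C)C | intermediate (not isolated)
15 | (2S)-5,7-dihydroxy-6-geranyl-2-(3-hydroxy-4-methoxyphenyl)-2,3-dihydro-4H-chromen-4-one (CNP0264411.1) | COc1ccc([C@@H]2CC(=O)c3c(cc(O)c(C/C=C(\C)CCC=C(C)C)c3O)O2)cc1O | target

## Summary

Total steps: 6. Longest linear sequence: 4 steps (steps 1, 2, 5, 6; equally 3, 4, 5, 6).

Steps most likely to fail, with fallbacks: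

Step 6 (double cyclisation; the ketene C-acylation is unproven, and premature heating would give a 2-pyrone). The fallback reverses the ring order and makes the C2–O1 bond with inversion. It sets out from 2: step 2 is run with (R)-BINOL to give, through the (3R)-O-TMS aldol adduct F1, the (3R)-hydroxy thioester F2. Coupling with the trianion of 10 as in step 5 gives the (9R)-triketo ester F3. Mg(OMe)2 in MeOH at 40 °C then effects the Claisen-mode cyclisation of the triketo ester (C6 onto C1, loss of tert-butanol) to the acylphloroglucinol (3R)-β-hydroxydihydrochalcone F4. An intramolecular Mitsunobu etherification (PPh3, DIAD, THF, 0 °C) through the less hindered 6'-OH inverts the carbinol and comes back to the route at 14; the 8-geranyl regioisomer from the 2'-OH is separated, and 14 is desilylated as in step 6.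

Step 5 (trianion acylation with a thioester carrying a free β-hydroxyl; proton transfer or retro-aldol may win). The fallback replaces the Claisen coupling by an aldol/oxidation sequence and sets out from 5 (with 10). TESOTf/2,6-lutidine gives the triethylsilyl ether F5. DIBAL-H at −78 °C reduces the thioester to the β-silyloxy aldehyde F6. The trianion of 10 adds to this aldehyde (polyanion aldol; no acidic OH, much more reactive electrophile) to give the C7 carbinol F7. Dess–Martin periodinane oxidises the β-hydroxy ketone to the TES-protected triketo ester F8. AcOH–THF–H2O removes the triethylsilyl group and the sequence comes back at 11.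

Step 2 (electron-rich aldehyde; rate, ee and sense of induction are the concerns). The fallback sets the stereocentre by asymmetric reduction and sets out from 2. The lithium enolate of S-tert-butyl thioacetate (CC(=O)SC(C)(C)C; LDA, THF, −78 °C) gives the racemic aldol F9. Dess–Martin oxidation gives the β-keto thioester F10. Noyori transfer hydrogenation with RuCl[(S,S)-TsDPEN](p-cymene) in HCO2H/Et3N, which reliably gives (S)-aryl carbinols, comes back at 5.

## Further compounds

F1 | step 6 | S-tert-butyl (3R)-3-[3-(tert-butyldimethylsilyloxy)-4-methoxyphenyl]-3-(trimethylsilyloxy)propanethioate | CC(C)(C)SC(=O)C[C@@H](O[Si](C)(C)C)c1ccc(OC)c(O[Si](C)(C)C(C)(C)C)c1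
F2 | step 6 | S-tert-butyl (3R)-3-[3-(tert-butyldimethylsilyloxy)-4-methoxyphenyl]-3-hydroxypropanethioate | CC(C)(C)SC(=O)C[C@@H](O)c1ccc(OC)c(O[Si](C)(C)C(C)(C)C)c1
F3 | step 6 | tert-butyl (9R)-9-[3-(tert-butyldimethylsilyloxy)-4-methoxyphenyl]-2-geranyl-9-hydroxy-3,5,7-trioxononanoate | CC(C)(C)OC(=O)C(C/C=C(\C)CCC=C(C)C)C(=O)CC(=O)CC(=O)C[C@@H](O)c1ccc(OC)c(O[Si](C)(C)C(C)(C)C)c1
F4 | step 6 | (3R)-3-[3-(tert-butyldimethylsilyloxy)-4-methoxyphenyl]-1-(3-geranyl-2,4,6-trihydroxyphenyl)-3-hydroxypropan-1-one | O=C(C[C@@H](O)c1ccc(OC)c(O[Si](C)(C)C(C)(C)C)c1)c1c(O)cc(O)c(C/C=C(\C)CCC=C(C)C)c1O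
F5 | step 5 | S-tert-butyl (3S)-3-[3-(tert-butyldimethylsilyloxy)-4-methoxyphenyl]-3-(triethylsilyloxy)propanethioate | CC(C)(C)SC(=O)C[C@H](O[Si](CC)(CC)CC)c1ccc(OC)c(O[Si](C)(C)C(C)(C)C)c1
F6 | step 5 | (3S)-3-[3-(tert-butyldimethylsilyloxy)-4-methoxyphenyl]-3-(triethylsilyloxy)propanal | O=CC[C@H](O[Si](CC)(CC)CC)c1ccc(OC)c(O[Si](C)(C)C(C)(C)C)c1
F7 | step 5 | tert-butyl (9S)-9-[3-(tert-butyldimethylsilyloxy)-4-methoxyphenyl]-2-geranyl-7-hydroxy-3,5-dioxo-9-(triethylsilyloxy)nonanoate | CC(C)(C)OC(=O)C(C/C=C(\C)CCC=C(C)C)C(=O)CC(=O)CC(O)C[C@H](O[Si](CC)(CC)CC)c1ccc(OC)c(O[Si](C)(C)C(C)(C)C)c1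
F8 | step 5 | tert-butyl (9S)-9-[3-(tert-butyldimethylsilyloxy)-4-methoxyphenyl]-2-geranyl-3,5,7-trioxo-9-(triethylsilyloxy)nonanoate | CC(C)(C)OC(=O)C(C/C=C(\C)CCC=C(C)C)C(=O)CC(=O)CC(=O)C[C@H](O[Si](CC)(CC)CC)c1ccc(OC)c(O[Si](C)(C)C(C)(C)C)c1
F9 | step 2 | S-tert-butyl 3-[3-(tert-butyldimethylsilyloxy)-4-methoxyphenyl]-3-hydroxypropanethioate (racemic) | CC(C)(C)SC(=O)CC(O)c1ccc(OC)c(O[Si](C)(C)C(C)(C)C)c1
F10 | step 2 | S-tert-butyl 3-[3-(tert-butyldimethylsilyloxy)-4-methoxyphenyl]-3-oxopropanethioate | CC(C)(C)SC(=O)CC(=O)c1ccc(OC)c(O[Si](C)(C)C(C)(C)C)c1
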